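If the making of target and its loss both run in step with [partner], their ratio contains neither [partner] nor the clock. Dividing one rate by the other then leaves a peak share of target that stays put when partner changes.

| setting | spring | noon | autumn | winter |
|---|---|---|---|---|
| starting material | 0.200 M | 0.200 M | 0.600 M | 0.200 M |
| partner | 0.400 M | 0.800 M | 0.400 M | 0.400 M |
| target |  |  |  | 0.200 M |
| time |  |  |  | 3.7 h |

| run | time / h | [target] / M |
|---|---|---|
| spring run | 0.15 | 0.0099 |
| spring run | 0.25 | 0.0159 |
| spring run | 0.43 | 0.0229 |
| spring run | 0.74 | 0.0333 |
| spring run | 1.3 | 0.0435 |
| spring run | 2.2 | 0.0484 |
| spring run | 3.7 | 0.0543 |
| noon run | 0.15 | 0.0188 |
| noon run | 0.25 | 0.0260 |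
| noon run | 0.43 | 0.0378 |
| noon run | 0.74 | 0.0452 |
| noon run | 1.3 | 0.0527 |
| noon run | 2.2 | 0.0548 |
| noon run | 3.7 | 0.0529 |
| autumn run | 0.15 | 0.0300 |
| autumn run | 0.25 | 0.0450 |
| autumn run | 0.43 | 0.0660 |
| autumn run | 0.74 | 0.0868 |
| autumn run | 1.3 | 0.1061 |
| autumn run | 2.2 | 0.1195 |
| autumn run | 3.7 | 0.1265 |

(each reading ± 6 × 10⁻⁴ M)

1. order of the initial rate in [starting material], near the charge of the spring run, the rate being that where two percent of its starting material are target (one fixed amount of target, the same in the runs compared)
2. order of the initial rate in [partner], near the charge of the spring run, the rate being that where two percent of its starting material are target
3. target in the winter run at 3.7 h, as a share of the starting material charged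

- Overall: starting material + partner -> target.
- Constant volume, constant temperature.
- "The second partner" is partner.
- An order is taken over about fifteen percent of the charge, up and down.
- A share of target counts the target that was charged too.

The orders come first. At the first reading, noon over spring gives an order in [partner] of 0.925, and autumn over spring gives an order in [starting material] of 1.01. My objection is that the scatter on that spring reading is 6.06 %, but this still leaves both orders near one.

Now the invariant. I call the made share 27.1 %: target formed per starting material charged, taken at the last spring reading. The highest noon reading gives 27.4 %, about the same, although the noon run has twice the partner of the spring run.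

My doubt is that a dying partner could flatten both curves too, and then target would be inert. But the last noon reading lies 0.00190 M below the highest, which is 2.24 standard deviations of such a difference between two readings. It is a thin signal, but target that merely stops being made cannot fall, so I treat target as consumed.

How much of the winter charge survives? In a rough sketch with one constant for both steps, a peak comes after one lifetime, so if the last spring reading stands at that peak, the share of the winter charge kept is 36.8 %. Adding the made share gives 63.9 %. The objection is that the spring readings were still climbing at the last one, which in the sketch puts the spring run short of one lifetime, so this figure is probably low. I commit to 63.9 % or somewhat above, and below the charged share.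

The forecast gives orders in [starting material] and [partner] of 1 and 1 and a winter value of 127 %, on these grounds: “This looks like an active species dying in step with partner, not product inhibition.”

The flask gives orders in [starting material] and [partner] of 1.1 and 1.0, and 89.6 % for the winter run.

    starting material + partner → target (1.030 /M/h)
    starting material + partner → side product (0.9072 /M/h)
    2 partner → lost reagent (0.7812 /M/h)
    target + partner → side product (0.9036 /M/h)

Taking the made share 27.1 % from the winter value leaves 62.5 % of the charge counted as kept, more than my 36.8 %. The winter run falls short of the forecast because target is consumed by partner. With that path taken away, the same winter run ends at 136 % instead of 89.6 %, a difference of 47 percentage points.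

The data are calculated on assumed constants; noise was put on by code.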